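(The runs come from a simulation for substances that don't exist, noise included.)

If the readings of a flask stop moving, reckon its end state and leave the clock out.

| flask | starting material | protic impurity | remark | time |
|---|---|---|---|---|
| epsilon | 1 M | 0.046 M | run made earlier |  |
| theta | 1 M | 0.28 M | run made earlier |  |
| beta | 1.6 M | 0.20 M | run made earlier |  |
| dusk | 0.50 M | 0.120 M |  | 3.0 d |
| midnight | 1.0 M | 0.0600 M |  | 3.0 d |
| summer | 3.0 M | 0.300 M |  | 3.0 d |
| autumn | 3.0 M | 0.400 M |  | 3.0 d |
| winter | 1.0 M | 0.200 M |  | 3.0 d |

- epsilon (time / d: product / %): 0.250: 55.2; 0.833: 61.0; 1.25: 60.2; 2.00: 59.4; 3.00: 60.7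
- theta (time / d: product / %): 0.250: 41.6; 0.417: 42.3; 0.833: 42.5; 1.67: 42.1; 3.00: 42.7
- beta (time / d: product / %): 0.250: 56.8; 0.417: 58.7; 0.833: 59.5; 1.67: 59.5; 3.00: 59.3

(standard deviation of a reading: 0.5 percentage points)

- a species is counted by the starting material in it: one product counts as two
- the earlier runs were read with a standard deviation of 0.5 percentage points
- a reading or a percentage of product counts all its forms, free or not

* ranking by amount of product, in percent of the starting material charged, from high to low, at 3.0 d (dusk / midnight / summer / autumn / winter)
* the amount of product, in percent of the starting material charged of the flask you put first, at 3.0 d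
* the amount of product, in percent of the starting material charged of the flask you put last, at 3.0 d

The earlier runs lie flat within the scatter from 0.833 d on, well before 3.0 d, so treat the new flasks as ended by then. Take one starting material away for each protic impurity, count each product as two, and use the last reading of the epsilon, theta and beta runs. On average these readings give 2.45 M⁻¹: this is the equilibrium quotient, c(product) divided by c(starting material) squared at the plateau. Solved with this reading, my own reckoning puts summer at 68.4% and dusk at 37.1%.

The forecast states its ground as “These agree within reading error, so K ≈ 2.4 M⁻¹.” It ranks summer > autumn > midnight > winter > dusk, with 68.3% for summer and 36.9% for dusk.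

The flasks give summer > autumn > midnight > winter > dusk, with 71.0% for summer and 36.8% for dusk.

    crystals ⇌ product, rate k1*(cs1 - [product]) while solid is left; crystals form when [product] > cs1 (solubility = 0.780 M, k = 0.0620 min⁻¹)
    2 starting material ⇌ product (K = 2.40 M⁻¹, k = 0.00300 M⁻¹ min⁻¹)
    starting material + protic impurity → quenched substrate (k = 0.0120 M⁻¹ min⁻¹)

Summer stands 2.7 percentage points above the forecast and holds 19.0% as crystals, counted in its product. Take them out: summer has 0.780 M of dissolved product and 0.570 M of starting material, and its quotient comes to 2.40 M⁻¹. Now take the neighbour flask, summer with 1.2 M of protic impurity. The quotient read from the earlier runs, 2.45 M⁻¹, gives it 0.644 M of product, or 42.9%, which is less than the solubility of 0.78 M. The neighbour flask holds 0% crystals and gives 42.8%.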